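The cyclohexane ring (C5–C10, elemane numbering) is closed last across C9–C10 by an intramolecular Nozaki–Hiyama–Kishi allylation. The quaternary C10 carrying vinyl (C1=C2) and methyl next to the C9 carbinol is the retron of a γ-selective addition of a (Z)-trisubstituted allylchromium to an aldehyde. One operation forms the ring and both C9 and C10, relayed from the trans-fused C7/C8 lactone, which locks the chair. The precursor is an open-chain α-methylene-γ-butyrolactone carrying the C9 aldehyde and, on C7, the C6 angelate and a C5 side chain ending in a neryl-type allylic bromide. Its four stereocentres stem from one purchased lactone through conjugate addition and an anti-Felkin syn-aldol.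

Key step: step 18

Remark on numbering: C10 is the quaternary ring carbon (C14 methyl, C1=C2 vinyl), C9 is CH–OAc, C8 the lactone O–CH, C7 the lactone ring CH, C6 is CH–O-angeloyl, C5 carries C4(=C15H2)–C3HO, and the lactone is C11(=C13H2)–C12(=O). The target is (5R,6S,7S,8R,9S,10S). "syn" and "anti" refer to the zigzag chain C4–C5–C6–C7–C8–C9.

Remark on materials: compounds 1, 8, 12 and 25 are taken as purchased.

Step 1
Reactants: 1 (5R)-5-(hydroxymethyl)oxolan-2-one
Product: 2 (5R)-5-[(tert-butyldiphenylsilyloxy)methyl]oxolan-2-one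
Conditions: TBDPSCl, imidazole, DMF, 0 °C to rt
Reagents that add atoms: tert-butyl(chloro)diphenylsilane CC(C)(C)[Si](Cl)(c1ccccc1)c1ccccc1
Why: Silyl ether formation at the only hydroxyl group should be clean and leaves the purchased stereocentre C8 untouched.

Step 2
Reactants: 2 (5R)-5-[(tert-butyldiphenylsilyloxy)methyl]oxolan-2-one
Product: 4 (5R)-5-[(tert-butyldiphenylsilyloxy)methyl]furan-2(5H)-one, via α-phenylselanyl lactone 3 (not isolated)
Conditions: lithium diisopropylamide, THF, −78 °C; PhSeBr; then H2O2 (30%), pyridine, CH2Cl2, 0 °C to rt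
Reagents that add atoms: none
Why: α-Selenenylation of the lactone enolate followed by oxidation and syn-elimination of the selenoxide (selenoxide elimination) should give the butenolide without involving C8.

Step 3
Reactants: 4 (5R)-5-[(tert-butyldiphenylsilyloxy)methyl]furan-2(5H)-one
Product: 5 (4S,5R)-5-[(tert-butyldiphenylsilyloxy)methyl]-4-ethenyloxolan-2-one
Conditions: CH2=CHMgBr, CuBr·SMe2 (10 mol%), THF, −78 °C; aq NH4Cl
Reagents that add atoms: vinylmagnesium bromide C=C[Mg]Br
Why: Copper-catalysed conjugate addition of the vinyl Grignard reagent should occur on the butenolide face opposite to the C8 silyloxymethyl group, which sets C7 trans to C8.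

Step 4
Reactants: 5 (4S,5R)-5-[(tert-butyldiphenylsilyloxy)methyl]-4-ethenyloxolan-2-one
Product: 7 (2R,3R)-2-[(tert-butyldiphenylsilyloxy)methyl]-5-oxooxolane-3-carbaldehyde, via ozonide 6 (not isolated)
Conditions: O3, CH2Cl2, −78 °C; then Me2S, −78 °C to rt
Reagents that add atoms: ozone [O-][O+]=O
Why: Ozonolysis with reductive work-up cleaves the only alkene to the C6 aldehyde, and the trans arrangement at C7 is also the thermodynamically preferred one.

Step 5
Reactants: 8 but-2-yn-1-ol
Product: 10 (2Z)-3-iodobut-2-en-1-ol, via cyclic alkenylalanate 9 (not isolated)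
Conditions: NaAlH2(OCH2CH2OMe)2, THF, 0 °C to rt; then I2, THF, −78 °C
Reagents that add atoms: iodine II
Why: Hydroxyl-directed trans-hydroalumination of the propargylic alcohol and iodinolysis of the cyclic alkenylalanate with retention should give the (Z)-iodide, the source of the later (Z)-geometry at C10=C1.

Step 6
Reactants: 10 (2Z)-3-iodobut-2-en-1-ol
Product: 11 tert-butyl{[(2Z)-3-iodobut-2-en-1-yl]oxy}diphenylsilane
Conditions: TBDPSCl, imidazole, CH2Cl2, rt
Reagents that add atoms: tert-butyl(chloro)diphenylsilane CC(C)(C)[Si](Cl)(c1ccccc1)c1ccccc1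
Why: Silyl ether formation protects the allylic C2 hydroxyl for the organolithium chemistry that follows.

Step 7
Reactants: 11 tert-butyl{[(2Z)-3-iodobut-2-en-1-yl]oxy}diphenylsilane; 12 racemic 2-{[(4-methoxybenzyl)oxy]methyl}oxirane
Product: 14 (4Z)-6-(tert-butyldiphenylsilyloxy)-1-(4-methoxybenzyloxy)-4-methylhex-4-en-2-ol, via (Z)-alkenyllithium 13 (not isolated)
Conditions: t-BuLi (2.1 equiv), Et2O, −78 °C; then 12, BF3·OEt2, −78 °C
Reagents that add atoms: none
Why: Iodine–lithium exchange keeps the alkene geometry and the BF3-activated epoxide is opened at its unsubstituted carbon (epoxide opening), which joins C5 to C10; the carbinol centre formed is removed in step 8.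

Step 8
Reactants: 14 (4Z)-6-(tert-butyldiphenylsilyloxy)-1-(4-methoxybenzyloxy)-4-methylhex-4-en-2-ol
Product: 15 (4Z)-6-(tert-butyldiphenylsilyloxy)-1-(4-methoxybenzyloxy)-4-methylhex-4-en-2-one
Conditions: Dess–Martin periodinane, NaHCO3, CH2Cl2, 0 °C
Reagents that add atoms: none
Why: Buffered Dess–Martin oxidation should give the β,γ-unsaturated ketone without migration of the double bond into conjugation.

Step 9
Reactants: 15 (4Z)-6-(tert-butyldiphenylsilyloxy)-1-(4-methoxybenzyloxy)-4-methylhex-4-en-2-one; 7 (2R,3R)-2-[(tert-butyldiphenylsilyloxy)methyl]-5-oxooxolane-3-carbaldehyde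
Product: 18 open-chain C5–C6 syn-aldol adduct (C4 ketone with free C6 hydroxyl), via dibutylboron (Z)-dienolate 16 (not isolated), via dibutylboron aldolate 17 (not isolated)
Conditions: Bu2BOTf, i-Pr2NEt, CH2Cl2, −78 to 0 °C; then 7, −78 to −20 °C; pH 7 buffer, MeOH, H2O2, 0 °C
Reagents that add atoms: none
Why: Enolisation should occur on the allylic side to give the (Z)-boron dienolate, which reacts at its α-carbon C5 through a Zimmerman–Traxler chair (boron aldol reaction) to set the 5,6-syn relation, while the known preference of (Z)-enolates for anti-Felkin attack on α-branched aldehydes (the Felkin arrangement suffers a syn-pentane contact) should place O6 anti to C11.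

Step 10
Reactants: 18 open-chain C5–C6 syn-aldol adduct
Product: 19 C6 triethylsilyl ether of the aldol adduct
Conditions: TESOTf, 2,6-lutidine, CH2Cl2, −78 °C
Reagents that add atoms: triethylsilyl trifluoromethanesulfonate CC[Si](CC)(CC)OS(=O)(=O)C(F)(F)F
Why: Silylation with the silyl triflate at low temperature protects the β-hydroxy ketone before retro-aldol cleavage or elimination can intervene.

Step 11
Reactants: 19 C6 triethylsilyl ether of the aldol adduct
Product: 20 C4-methylene compound (C4=C15)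
Conditions: Zn, CH2Br2, TiCl4, THF/CH2Cl2, 0 °C to rt
Reagents that add atoms: dibromomethane BrCBr
Why: Takai–Lombardo methylenation is non-basic, so the ketone next to the epimerisable C5 should be converted into the C4=C15 methylene group without epimerisation or β-elimination, and the lactone is inert to the reagent.

Step 12
Reactants: 20 C4-methylene compound
Product: 23 α-methylene lactone (C11=C13) bearing the C6 triethylsilyl ether, via Mannich base 21 (not isolated), via ammonium iodide 22 (not isolated)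
Conditions: lithium diisopropylamide, THF, −78 °C; CH2=NMe2+ I−, −78 °C to rt; then MeI, MeOH, rt; then aq NaHCO3, CH2Cl2
Reagents that add atoms: N,N-dimethylmethyleneiminium iodide (Eschenmoser's salt) C=[N+](C)C.[I-]
Why: Kinetic deprotonation of the lactone at C11, Mannich reaction with Eschenmoser's salt, quaternisation and Hofmann-type elimination is the standard α-methylenation of γ-butyrolactones and creates no stereocentre.

Step 13
Reactants: 23 α-methylene lactone bearing the C6 triethylsilyl ether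
Product: 24 C6 alcohol
Conditions: HF·pyridine, pyridine, THF, 0 °C
Reagents that add atoms: none
Why: Buffered HF·pyridine should cleave the triethylsilyl ether much faster than the two primary tert-butyldiphenylsilyl ethers (selective desilylation).

Step 14
Reactants: 24 C6 alcohol; 25 angelic acid
Product: 27 C6 angelate, via mixed anhydride 26 (not isolated)
Conditions: 25, 2,4,6-Cl3C6H2COCl, Et3N, toluene, rt; then 24, 75 °C
Reagents that add atoms: none
Why: Yamaguchi-type esterification through the preformed mixed anhydride without a nucleophilic catalyst is the established way to attach an angeloyl group with retention of its (Z)-geometry, and C6 keeps its configuration because its C–O bond is not broken.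

Step 15
Reactants: 27 C6 angelate
Product: 28 C2,C9-diol
Conditions: Bu4NF, AcOH, THF, 0 °C to rt
Reagents that add atoms: none
Why: Fluoride buffered with acetic acid should cleave both silyl ethers (desilylation) without attacking the esters or the α-methylene lactone.

Step 16
Reactants: 28 C2,C9-diol
Product: 29 C2 allylic bromide with free C9 hydroxyl
Conditions: NBS, Me2S, CH2Cl2, −20 to 0 °C
Reagents that add atoms: N-bromosuccinimide O=C1CCC(=O)N1Br
Why: In the Corey–Kim halogenation only the allylic alkoxysulfonium ion collapses to the bromide, by SN2 displacement without allylic shift or loss of the (Z)-geometry, while the saturated C9 alcohol is recovered on work-up.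

Step 17
Reactants: 29 C2 allylic bromide with free C9 hydroxyl
Product: 30 bromo aldehyde (cyclisation precursor)
Conditions: Dess–Martin periodinane, NaHCO3, CH2Cl2, 0 °C
Reagents that add atoms: none
Why: Dess–Martin oxidation is neutral and fast, so the primary alcohol should give the C9 aldehyde without epimerisation at C8 or loss of the allylic bromide.

Step 18
Reactants: 30 bromo aldehyde (cyclisation precursor)
Product: 32 cyclised C9 alcohol (9-hydroxy elemanolide with C3 4-methoxybenzyl ether), via allylchromium dichloride 31 (not isolated)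
Conditions: CrCl2 (10 equiv), degassed THF, 0.003 M, slow addition of 30, rt
Reagents that add atoms: none
Why: Two equivalents of CrCl2 (divalent chromium) reduce the allylic bromide to the σ-allylchromium dichloride 31 (trivalent chromium), which adds to the C9 aldehyde through its γ-carbon C10 in a closed six-membered Zimmerman–Traxler transition state with allylic transposition, so that C1=C2 emerges as the vinyl group. The closest known reaction type is the intramolecular Nozaki–Hiyama–Kishi (Barbier-type) carbonyl allylation with γ,γ-disubstituted allylic halides. The cyclohexane ring C5–C10 is closed by 6-exo-trig attack on the aldehyde carbon, the eight-membered alternative from α-attack being disfavoured by the cyclic transition state. C10 is set by the (Z)-geometry of the allyl unit (C5 axial and CH3 equatorial in the metallacycle, hence CH3 axial and vinyl equatorial on the new chair), and C9 by the equatorial placement of C8 in the metallacycle, which makes the C9 oxygen axial and cis to the vinyl group. Which chair forms is dictated by the trans-disubstituted lactone at C7/C8 (both ring bonds equatorial) and the equatorial C5 side chain. The step needs γ- over α-regioselectivity, retention of the (Z)-geometry until the C–C bond forms and chemoselectivity over the α-methylene lactone and the two esters; these should be secured by the closed transition state, fast intramolecular capture at high dilution and the inertness of esters and enoates to CrCl2.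

Step 19
Reactants: 32 cyclised C9 alcohol
Product: 33 C9 acetate
Conditions: Ac2O, DMAP, pyridine, CH2Cl2, rt
Reagents that add atoms: acetic anhydride CC(=O)OC(C)=O
Why: DMAP-catalysed acylation should acetylate the only free hydroxyl group, the axial C9–OH, with retention.

Step 20
Reactants: 33 C9 acetate
Product: 34 C3 allylic alcohol
Conditions: DDQ, CH2Cl2/pH 7 buffer, 0 °C
Reagents that add atoms: none
Why: Oxidative cleavage of the 4-methoxybenzyl ether by DDQ through the benzylic oxocarbenium ion is compatible with the esters and alkenes present.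

Step 21
Reactants: 34 C3 allylic alcohol
Product: 35 (3aS,4S,5R,6S,7S,7aR)-7-acetoxy-6-ethenyl-6-methyl-3-methylidene-2-oxo-5-(3-oxoprop-1-en-2-yl)octahydro-1-benzofuran-4-yl (2Z)-2-methylbut-2-enoate
Conditions: MnO2, CH2Cl2, rt
Reagents that add atoms: none
Why: MnO2 oxidises the primary allylic alcohol selectively to the 2-substituted acrolein (allylic oxidation) under neutral heterogeneous conditions, which should avoid epimerisation or double-bond migration at the γ-position C5.

Compound list

1 | (5R)-5-(hydroxymethyl)oxolan-2-one | OC[C@@H]1OC(=O)CC1 | starting material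
2 | (5R)-5-[(tert-butyldiphenylsilyloxy)methyl]oxolan-2-one | CC(C)(C)[Si](OC[C@@H]1OC(=O)CC1)(c1ccccc1)c1ccccc1 | intermediate
3 | α-phenylselanyl lactone (C11 epimers) | CC(C)(C)[Si](OC[C@@H]1OC(=O)C([Se]c2ccccc2)C1)(c1ccccc1)c1ccccc1 | intermediate (not isolated)
4 | (5R)-5-[(tert-butyldiphenylsilyloxy)methyl]furan-2(5H)-one | CC(C)(C)[Si](OC[C@@H]1OC(=O)C=C1)(c1ccccc1)c1ccccc1 | intermediate
5 | (4S,5R)-5-[(tert-butyldiphenylsilyloxy)methyl]-4-ethenyloxolan-2-one (7,8-trans) | CC(C)(C)[Si](OC[C@@H]1OC(=O)C[C@H]1C=C)(c1ccccc1)c1ccccc1 | intermediate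
6 | ozonide of 5 (1,2,4-trioxolane at C6) | CC(C)(C)[Si](OC[C@@H]1OC(=O)C[C@H]1C1OCOO1)(c1ccccc1)c1ccccc1 | intermediate (not isolated)
7 | (2R,3R)-2-[(tert-butyldiphenylsilyloxy)methyl]-5-oxooxolane-3-carbaldehyde (C6 aldehyde; 7,8-trans) | CC(C)(C)[Si](OC[C@@H]1OC(=O)C[C@H]1C=O)(c1ccccc1)c1ccccc1 | intermediate
8 | but-2-yn-1-ol | CC#CCO | starting material
9 | sodium cyclic (Z)-alkenylalanate (five-membered oxaaluminacycle with two 2-methoxyethoxy groups on aluminium) | CC1=CCO[Al-]1(OCCOC)OCCOC.[Na+] | intermediate (not isolated)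
10 | (2Z)-3-iodobut-2-en-1-ol | C/C(I)=C/CO | intermediate
11 | tert-butyl{[(2Z)-3-iodobut-2-en-1-yl]oxy}diphenylsilane | C/C(I)=C/CO[Si](c1ccccc1)(c1ccccc1)C(C)(C)C | intermediate
12 | 2-{[(4-methoxybenzyl)oxy]methyl}oxirane (racemic) | COc1ccc(COCC2CO2)cc1 | starting material
13 | (Z)-alkenyllithium from 11 | C/C([Li])=C/CO[Si](c1ccccc1)(c1ccccc1)C(C)(C)C | intermediate (not isolated)
14 | (4Z)-6-(tert-butyldiphenylsilyloxy)-1-(4-methoxybenzyloxy)-4-methylhex-4-en-2-ol (racemic carbinol) | COc1ccc(COCC(O)C/C(C)=C\CO[Si](c2ccccc2)(c2ccccc2)C(C)(C)C)cc1 | intermediate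
15 | (4Z)-6-(tert-butyldiphenylsilyloxy)-1-(4-methoxybenzyloxy)-4-methylhex-4-en-2-one | COc1ccc(COCC(=O)C/C(C)=C\CO[Si](c2ccccc2)(c2ccccc2)C(C)(C)C)cc1 | intermediate
16 | dibutylboron (Z)-dienolate of 15 (boron on the C4 oxygen, C4=C5 enolate, C10=C1 retained Z) | CCCCB(CCCC)O/C(COCc1ccc(OC)cc1)=C\C(C)=C/CO[Si](c1ccccc1)(c1ccccc1)C(C)(C)C | intermediate (not isolated)
17 | dibutylboron aldolate of 18 | CC(C)(C)[Si](OC[C@@H]1OC(=O)C[C@H]1[C@@H](OB(CCCC)CCCC)[C@H](/C(C)=C\CO[Si](c2ccccc2)(c2ccccc2)C(C)(C)C)C(=O)COCc2ccc(OC)cc2)(c3ccccc3)c3ccccc3 | intermediate (not isolated)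
18 | open-chain aldol adduct: C4 ketone, C6–OH, 5,6-syn, 6,7-anti, 7,8-trans lactone; C2 and C9 tert-butyldiphenylsilyl ethers, C3 4-methoxybenzyl ether | CC(C)(C)[Si](OC[C@@H]1OC(=O)C[C@H]1[C@@H](O)[C@H](/C(C)=C\CO[Si](c2ccccc2)(c2ccccc2)C(C)(C)C)C(=O)COCc2ccc(OC)cc2)(c3ccccc3)c3ccccc3 | intermediate
19 | C6 triethylsilyl ether of 18 | CC(C)(C)[Si](OC[C@@H]1OC(=O)C[C@H]1[C@@H](O[Si](CC)(CC)CC)[C@H](/C(C)=C\CO[Si](c2ccccc2)(c2ccccc2)C(C)(C)C)C(=O)COCc2ccc(OC)cc2)(c3ccccc3)c3ccccc3 | intermediate
20 | C4-methylene compound (C4=C15 in place of the ketone of 19) | CC(C)(C)[Si](OC[C@@H]1OC(=O)C[C@H]1[C@@H](O[Si](CC)(CC)CC)[C@H](/C(C)=C\CO[Si](c2ccccc2)(c2ccccc2)C(C)(C)C)C(=C)COCc2ccc(OC)cc2)(c3ccccc3)c3ccccc3 | intermediate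
21 | Mannich base (C11 dimethylaminomethyl lactone; C11 configuration not defined) | CC(C)(C)[Si](OC[C@@H]1OC(=O)C(CN(C)C)[C@H]1[C@@H](O[Si](CC)(CC)CC)[C@H](/C(C)=C\CO[Si](c2ccccc2)(c2ccccc2)C(C)(C)C)C(=C)COCc2ccc(OC)cc2)(c3ccccc3)c3ccccc3 | intermediate (not isolated)
22 | trimethylammonium iodide of 21 | CC(C)(C)[Si](OC[C@@H]1OC(=O)C(C[N+](C)(C)C)[C@H]1[C@@H](O[Si](CC)(CC)CC)[C@H](/C(C)=C\CO[Si](c2ccccc2)(c2ccccc2)C(C)(C)C)C(=C)COCc2ccc(OC)cc2)(c3ccccc3)c3ccccc3.[I-] | intermediate (not isolated)
23 | α-methylene lactone (C11=C13) with C6 triethylsilyl ether | CC(C)(C)[Si](OC[C@@H]1OC(=O)C(=C)[C@H]1[C@@H](O[Si](CC)(CC)CC)[C@H](/C(C)=C\CO[Si](c2ccccc2)(c2ccccc2)C(C)(C)C)C(=C)COCc2ccc(OC)cc2)(c3ccccc3)c3ccccc3 | intermediate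
24 | C6 alcohol (α-methylene lactone; C2 and C9 silyl ethers; C3 4-methoxybenzyl ether) | CC(C)(C)[Si](OC[C@@H]1OC(=O)C(=C)[C@H]1[C@@H](O)[C@H](/C(C)=C\CO[Si](c2ccccc2)(c2ccccc2)C(C)(C)C)C(=C)COCc2ccc(OC)cc2)(c3ccccc3)c3ccccc3 | intermediate
25 | angelic acid, (2Z)-2-methylbut-2-enoic acid | C/C=C(/C)C(=O)O | starting material
26 | angelic 2,4,6-trichlorobenzoic mixed anhydride | C/C=C(/C)C(=O)OC(=O)c1c(Cl)cc(Cl)cc1Cl | intermediate (not isolated)
27 | C6 angelate (C2 and C9 tert-butyldiphenylsilyl ethers) | CC(C)(C)[Si](OC[C@@H]1OC(=O)C(=C)[C@H]1[C@@H](OC(=O)/C(C)=C\C)[C@H](/C(C)=C\CO[Si](c2ccccc2)(c2ccccc2)C(C)(C)C)C(=C)COCc2ccc(OC)cc2)(c3ccccc3)c3ccccc3 | intermediate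
28 | C2,C9-diol | OC[C@@H]1OC(=O)C(=C)[C@H]1[C@@H](OC(=O)/C(C)=C\C)[C@H](/C(C)=C\CO)C(=C)COCc1ccc(OC)cc1 | intermediate
29 | C2 (Z)-allylic bromide with free C9 hydroxyl | OC[C@@H]1OC(=O)C(=C)[C@H]1[C@@H](OC(=O)/C(C)=C\C)[C@H](/C(C)=C\CBr)C(=C)COCc1ccc(OC)cc1 | intermediate
30 | bromo aldehyde: C9 aldehyde on the lactone, (Z)-allylic bromide at C2 | O=C[C@@H]1OC(=O)C(=C)[C@H]1[C@@H](OC(=O)/C(C)=C\C)[C@H](/C(C)=C\CBr)C(=C)COCc1ccc(OC)cc1 | intermediate
31 | (Z)-allylchromium dichloride (chromium on C2) | O=C[C@@H]1OC(=O)C(=C)[C@H]1[C@@H](OC(=O)/C(C)=C\C)[C@H](/C(C)=C\C[Cr](Cl)Cl)C(=C)COCc1ccc(OC)cc1 | intermediate (not isolated)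
32 | cyclised C9 alcohol: 9α-hydroxy elemanolide with 10β-methyl, 10α-vinyl, 6β-angelate, C3 4-methoxybenzyl ether | C=C[C@]1(C)[C@H](O)[C@@H]2OC(=O)C(=C)[C@H]2[C@@H](OC(=O)/C(C)=C\C)[C@H]1C(=C)COCc1ccc(OC)cc1 | intermediate
33 | C9 acetate | C=C[C@]1(C)[C@H](OC(C)=O)[C@@H]2OC(=O)C(=C)[C@H]2[C@@H](OC(=O)/C(C)=C\C)[C@H]1C(=C)COCc1ccc(OC)cc1 | intermediate
34 | C3 allylic alcohol | C=C[C@]1(C)[C@H](OC(C)=O)[C@@H]2OC(=O)C(=C)[C@H]2[C@@H](OC(=O)/C(C)=C\C)[C@H]1C(=C)CO | intermediate
35 | (3aS,4S,5R,6S,7S,7aR)-7-acetoxy-6-ethenyl-6-methyl-3-methylidene-2-oxo-5-(3-oxoprop-1-en-2-yl)octahydro-1-benzofuran-4-yl (2Z)-2-methylbut-2-enoate | C=C[C@]1(C)[C@H](OC(C)=O)[C@@H]2OC(=O)C(=C)[C@H]2[C@@H](OC(=O)/C(C)=C\C)[C@H]1C(=C)C=O | target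

Total step count: 21.
Longest linear sequence: 17 steps (steps 1–4 followed by 9–21; the branch 5–8 followed by 9–21 is equally long).

Steps most likely to fail

1. Step 9 (aldol union). The process at risk is the π-facial selectivity at aldehyde 7: attack in the Felkin sense, or erosion of the syn selectivity, would form C5 and C6 with the wrong sense relative to C7. The fallback is a Felkin-matched anti-aldol followed by inversion at C6, and it sets out from 15 and 7. Enolisation of 15 with (c-C6H11)2BCl and Et3N should give the (E)-dicyclohexylboron dienolate F1. (E)-Enolates add to α-branched aldehydes in the Felkin sense through the chair, so the boron aldolate F2 and, after oxidative work-up, the 5,6-anti-6,7-syn aldol adduct F3 should result, in which C5 has the target configuration and C6 is epimeric. F3 is carried through the operations of steps 10 to 13: the triethylsilyl ether F4, the C4-methylene compound F5, the Mannich base F6, the ammonium iodide F7, the α-methylene lactone F8 and the C6-epimeric alcohol F9. A Mitsunobu esterification of F9 with angelic acid 25 (PPh3, diisopropyl azodicarboxylate, toluene, 0 °C to rt) should then invert C6 and install the ester in one operation, and the route is rejoined at 27.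

2. Step 18 (ring closure). The processes at risk are isomerisation of the (Z)-allylchromium before the C–C bond forms (which would give C9/C10 diastereomers), protonolysis of the allylmetal, and attack through the α-carbon. The fallback closes the same bond by intramolecular allylboration, whose allylmetal is configurationally stable, and it sets out from 29. Borylation with bis(pinacolato)diboron and catalytic Pd2(dba)3 (zerovalent palladium) in THF should give the (Z)-allyl pinacolboronate F10 with retention of geometry. Dess–Martin oxidation then gives the boronate aldehyde F11, which should cyclise on standing through the same chair transition state to the cyclic borate F12. Aqueous work-up releases the alcohol and the route is rejoined at 32.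

3. Step 14 (angeloylation). The processes at risk are slow acylation of the hindered C6 hydroxyl, Z-to-E isomerisation to the tiglate, and base-induced migration of the exocyclic lactone double bond or translactonisation at 75 °C. The fallback builds the angelate on the alcohol by a Z-selective olefination and sets out from 24. Esterification with 2-[bis(2,2,2-trifluoroethoxy)phosphoryl]propanoic acid (DCC, DMAP, CH2Cl2, rt) should give the phosphonate ester F13. A Still–Gennari olefination (KN(SiMe3)2, 18-crown-6, THF, −78 °C, acetaldehyde) should then deliver the (Z)-2-methylbut-2-enoate, and the route is rejoined at 27.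

Further compounds

F1 | step 9 | (E)-dicyclohexylboron dienolate of 15 | C1CCCCC1B(C1CCCCC1)O/C(COCc1ccc(OC)cc1)=C/C(C)=C\CO[Si](c1ccccc1)(c1ccccc1)C(C)(C)C
F2 | step 9 | dicyclohexylboron aldolate of F3 | CC(C)(C)[Si](OC[C@@H]1OC(=O)C[C@H]1[C@H](OB(C2CCCCC2)C2CCCCC2)[C@H](/C(C)=C\CO[Si](c2ccccc2)(c2ccccc2)C(C)(C)C)C(=O)COCc2ccc(OC)cc2)(c3ccccc3)c3ccccc3
F3 | step 9 | 5,6-anti-6,7-syn aldol adduct (C6 epimer of 18) | CC(C)(C)[Si](OC[C@@H]1OC(=O)C[C@H]1[C@H](O)[C@H](/C(C)=C\CO[Si](c2ccccc2)(c2ccccc2)C(C)(C)C)C(=O)COCc2ccc(OC)cc2)(c3ccccc3)c3ccccc3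
F4 | step 9 | C6 triethylsilyl ether of F3 (C6 epimer of 19) | CC(C)(C)[Si](OC[C@@H]1OC(=O)C[C@H]1[C@H](O[Si](CC)(CC)CC)[C@H](/C(C)=C\CO[Si](c2ccccc2)(c2ccccc2)C(C)(C)C)C(=O)COCc2ccc(OC)cc2)(c3ccccc3)c3ccccc3
F5 | step 9 | C4-methylene compound (C6 epimer of 20) | CC(C)(C)[Si](OC[C@@H]1OC(=O)C[C@H]1[C@H](O[Si](CC)(CC)CC)[C@H](/C(C)=C\CO[Si](c2ccccc2)(c2ccccc2)C(C)(C)C)C(=C)COCc2ccc(OC)cc2)(c3ccccc3)c3ccccc3
F6 | step 9 | Mannich base (C6 epimer of 21) | CC(C)(C)[Si](OC[C@@H]1OC(=O)C(CN(C)C)[C@H]1[C@H](O[Si](CC)(CC)CC)[C@H](/C(C)=C\CO[Si](c2ccccc2)(c2ccccc2)C(C)(C)C)C(=C)COCc2ccc(OC)cc2)(c3ccccc3)c3ccccc3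
F7 | step 9 | ammonium iodide (C6 epimer of 22) | CC(C)(C)[Si](OC[C@@H]1OC(=O)C(C[N+](C)(C)C)[C@H]1[C@H](O[Si](CC)(CC)CC)[C@H](/C(C)=C\CO[Si](c2ccccc2)(c2ccccc2)C(C)(C)C)C(=C)COCc2ccc(OC)cc2)(c3ccccc3)c3ccccc3.[I-]
F8 | step 9 | α-methylene lactone (C6 epimer of 23) | CC(C)(C)[Si](OC[C@@H]1OC(=O)C(=C)[C@H]1[C@H](O[Si](CC)(CC)CC)[C@H](/C(C)=C\CO[Si](c2ccccc2)(c2ccccc2)C(C)(C)C)C(=C)COCc2ccc(OC)cc2)(c3ccccc3)c3ccccc3
F9 | step 9 | C6-epimeric alcohol (C6 epimer of 24) | CC(C)(C)[Si](OC[C@@H]1OC(=O)C(=C)[C@H]1[C@H](O)[C@H](/C(C)=C\CO[Si](c2ccccc2)(c2ccccc2)C(C)(C)C)C(=C)COCc2ccc(OC)cc2)(c3ccccc3)c3ccccc3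
F10 | step 18 | (Z)-allyl pinacolboronate with free C9 hydroxyl | OC[C@@H]1OC(=O)C(=C)[C@H]1[C@@H](OC(=O)/C(C)=C\C)[C@H](/C(C)=C\CB2OC(C)(C)C(C)(C)O2)C(=C)COCc1ccc(OC)cc1
F11 | step 18 | (Z)-allyl pinacolboronate C9 aldehyde | O=C[C@@H]1OC(=O)C(=C)[C@H]1[C@@H](OC(=O)/C(C)=C\C)[C@H](/C(C)=C\CB2OC(C)(C)C(C)(C)O2)C(=C)COCc1ccc(OC)cc1
F12 | step 18 | pinacol borate of 32 (C9–O–B) | C=C[C@]1(C)[C@H](OB3OC(C)(C)C(C)(C)O3)[C@@H]2OC(=O)C(=C)[C@H]2[C@@H](OC(=O)/C(C)=C\C)[C@H]1C(=C)COCc1ccc(OC)cc1
F13 | step 14 | C6 2-[bis(2,2,2-trifluoroethoxy)phosphoryl]propanoate of 24 | CC(C)(C)[Si](OC[C@@H]1OC(=O)C(=C)[C@H]1[C@@H](OC(=O)C(C)P(=O)(OCC(F)(F)F)OCC(F)(F)F)[C@H](/C(C)=C\CO[Si](c2ccccc2)(c2ccccc2)C(C)(C)C)C(=C)COCc2ccc(OC)cc2)(c3ccccc3)c3ccccc3
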